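## Retrosynthetic overview

- Target ⇒ (7S)-germacrene A + a C-methyl β-triketone. One electrolysis makes the C16–C1 and C5–C10 bonds and adds water at C4, so rings A and B of the decalin form together, last.
- (7S)-Germacrene A ⇒ enol triflate ⇒ anionic oxy-Cope ring expansion of a trans-1,2-dialkenylcyclohexanol (six-membered → ten-membered ring).
- Dialkenylcyclohexanol ⇒ (S)-carvone by conjugate reduction, α-vinylation and isopropenyl addition. C7 of the target is the carvone stereocentre and relays the other four.
- Triketone ⇒ phloroglucinol by Friedel–Crafts isovalerylation and dearomatizing C-trimethylation.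
- Ring order: cyclohexane (purchased) → cyclodecadiene (step 4) → trans-decalin (step 8); the trione ring comes from the arene.

Assumption: germacrane/eudesmane locants (C1–C15, with C16 for the linking CH2) are used for the terpene part, and all β-triketones are written as the enol tautomer that appears in the target SMILES.

## Route

Step 1
Reactants: 1 (S)-(+)-carvone
Product: 2 (2S,5S)-dihydrocarvone (trans isomer shown; the C2 epimers are used together)
Conditions: LiBH(s-Bu)3 (1.1 equiv), THF, −78 °C; H2O
Reagents that add atoms: none
Why: Conjugate hydride reduction of the β-unsubstituted enone by the bulky trialkylborohydride leaves the isopropenyl group and C5 untouched, and the C2 epimer ratio does not matter because C2 is re-enolized in step 2.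

Step 2
Reactants: 2 (2S,5S)-dihydrocarvone
Product: 4 (2S,5S)-2-methyl-5-(prop-1-en-2-yl)-2-vinylcyclohexan-1-one, via sulfoxide adduct 3 (not isolated)
Conditions: KH (1.05 equiv), THF, 0 → 23 °C; PhS(O)CH=CH2 (1.2 equiv), 0 → 23 °C; H2O; crude 3 in PhMe, CaCO3, 110 °C
Reagents that add atoms: phenyl vinyl sulfoxide, C=CS(=O)c1ccccc1
Why: Michael addition of the more substituted (thermodynamic) potassium enolate to the vinyl sulfoxide followed by thermal syn-elimination of the sulfoxide is the standard α-vinylation that gives quaternary 2-methyl-2-vinylcyclohexanones, and the chain enters axially on the face cis to the equatorial C5 isopropenyl group (the sense seen in Robinson annulations of dihydrocarvone), so C5 sets C2.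

Step 3
Reactants: 4 (2S,5S)-2-methyl-5-(prop-1-en-2-yl)-2-vinylcyclohexan-1-one
Product: 5 (1R,2S,5S)-2-methyl-1,5-di(prop-1-en-2-yl)-2-vinylcyclohexan-1-ol (new isopropenyl trans to vinyl; OH cis to vinyl)
Conditions: CH2=C(CH3)MgBr (2 equiv), CeCl3 (2 equiv), THF, −78 → 0 °C; H2O
Reagents that add atoms: isopropenylmagnesium bromide, C=C(C)[Mg]Br
Why: CeCl3-promoted 1,2-addition of the Grignard reagent (enolization suppressed) occurs axially, anti to the axial C2 vinyl group of the chair that keeps the C5 isopropenyl equatorial, which gives the trans-1,2-dialkenyl carbinol needed for a chair oxy-Cope transition state, and the minor cis isomer is removed by chromatography.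

Step 4
Reactants: 5 (1R,2S,5S)-2-methyl-1,5-di(prop-1-en-2-yl)-2-vinylcyclohexan-1-ol
Product: 7 (7S,1(10)E,4Z)-germacra-1(10),4,11-trien-5-yl trifluoromethanesulfonate, via potassium germacradienolate 6 (not isolated)
Conditions: KH (1.5 equiv), 18-crown-6 (0.2 equiv), THF, 0 → 40 °C; PhNTf2 (1.3 equiv), −78 → 0 °C
Reagents that add atoms: N-phenylbis(trifluoromethanesulfonimide), O=S(=O)(N(c1ccccc1)S(=O)(=O)C(F)(F)F)C(F)(F)F
Why: Anionic oxy-Cope rearrangement of the potassium alkoxide through the chair transition state with both ring bonds equatorial gives the E-configured C1=C10 alkene and a geometrically defined tetrasubstituted enolate (ring carbons C3 and C6 trans across C4=C5) that is O-sulfonylated in the same flask, while C7 is untouched and the carbinol and quaternary centres are deliberately erased.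

Step 5
Reactants: 7 (7S,1(10)E,4Z)-germacra-1(10),4,11-trien-5-yl trifluoromethanesulfonate
Product: 8 (7S)-germacrene A [(7S,1(10)E,4E)-germacra-1(10),4,11-triene]
Conditions: Pd(OAc)2 (5 mol%), PPh3 (10 mol%), HCO2H (2 equiv), Bu3N (3 equiv), DMF, 40 °C; pentane extraction, basic alumina, stored cold
Reagents that add atoms: none
Why: Palladium-catalysed formate reduction of the enol triflate (oxidative addition, formate exchange, decarboxylation, reductive elimination) replaces OTf by H with retention of alkene geometry under buffered mild conditions that avoid Cope rearrangement or acid cyclization of the germacrene.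

Step 6
Reactants: 9 phloroglucinol
Product: 10 3-methyl-1-(2,4,6-trihydroxyphenyl)butan-1-one
Conditions: 3-methylbutanoyl chloride (1.05 equiv), AlCl3 (3 equiv), PhNO2, 23 → 65 °C; aq. HCl work-up
Reagents that add atoms: 3-methylbutanoyl chloride, CC(C)CC(Cl)=O
Why: Friedel–Crafts C-acylation of the electron-rich triphenol stops cleanly at the mono-ketone because the acyl group deactivates the ring.

Step 7
Reactants: 10 3-methyl-1-(2,4,6-trihydroxyphenyl)butan-1-one
Product: 11 3,5-dihydroxy-4,6,6-trimethyl-2-(3-methylbutanoyl)cyclohexa-2,4-dien-1-one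
Conditions: MeI (3.1 equiv), NaOMe (3.1 equiv), MeOH, 0 → 23 °C; chromatography to remove the tetramethyl by-product
Reagents that add atoms: iodomethane, CI
Why: Base-mediated dearomatizing C-methylation of the acylphloroglucinol with three equivalents of MeI gives the gem-dimethyl/monomethyl trione, which is the only constitution possible for three C-methylations of the two free ring carbons.

Step 8
Reactants: 8 (7S)-germacrene A; 11 3,5-dihydroxy-4,6,6-trimethyl-2-(3-methylbutanoyl)cyclohexa-2,4-dien-1-one
Product: 13 CNP0490948.1 [(1R,4S,5S,7S,10R)-1-{[2,6-dihydroxy-3,3-dimethyl-5-(3-methylbutanoyl)-4-oxocyclohexa-1,5-dien-1-yl]methyl}eudesm-11-en-4-ol], via methylene-trione 12 (not isolated)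
Conditions: undivided cell, graphite-felt anode, Pt cathode, constant current (2.2 F per mol of 11), 8 (1.0 equiv), 11 (1.5 equiv), TEMPO (20 mol%), 2,6-lutidine (2 equiv), LiClO4 (0.1 M), acetone/H2O (4:1), 0 °C
Reagents that add atoms: water, O
Why: Proposed new method: anodically regenerated TEMPO (aminoxyl/oxoammonium couple) dehydrogenates the enolized C-methyl group of 11 to the α-methylene β-triketone 12 at a potential well below that of the alkenes, and in buffered aqueous acetone C1 of the strained C1=C10 alkene of crown-shaped 8 (isopropenyl equatorial) attacks the CH2 of 12, the developing C10 cation is captured transannularly by C5 of the C4=C5 alkene and the C4 cation by water, so that two stereospecific anti additions across the two E-alkenes give the trans-decalin with equatorial C1 side chain, equatorial C4 hydroxyl, axial C4 methyl and the C10 methyl cis to the C7 isopropenyl group, all relayed from C7, the closest known reactions being the Ag2O/TEMPO oxidation of such C-methyl triones to the same methide for hetero-Diels–Alder trapping by terpenes, anodic generation of o-quinone methides, and the proton-induced transannular cyclization of germacrene A to selin-11-en-4-ol.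

## Compound list

1 | (S)-(+)-carvone [(5S)-2-methyl-5-(prop-1-en-2-yl)cyclohex-2-en-1-one] | CC1=CC[C@@H](CC1=O)C(C)=C | starting material
2 | (2S,5S)-dihydrocarvone (trans isomer; C2 epimers used together) | C[C@H]1CC[C@@H](CC1=O)C(C)=C | intermediate
3 | (2S,5S)-2-methyl-2-[2-(phenylsulfinyl)ethyl]-5-(prop-1-en-2-yl)cyclohexan-1-one (chain cis to isopropenyl; mixture at sulfur) | C[C@@]1(CCS(=O)c2ccccc2)CC[C@@H](CC1=O)C(C)=C | intermediate
4 | (2S,5S)-2-methyl-5-(prop-1-en-2-yl)-2-vinylcyclohexan-1-one (vinyl cis to isopropenyl) | C[C@@]1(C=C)CC[C@@H](CC1=O)C(C)=C | intermediate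
5 | (1R,2S,5S)-2-methyl-1,5-di(prop-1-en-2-yl)-2-vinylcyclohexan-1-ol (C1 isopropenyl trans to vinyl) | C=C(C)[C@]1(O)C[C@@H](C(C)=C)CC[C@@]1(C)C=C | intermediate
6 | potassium (7S,1(10)E,4Z)-germacra-1(10),4,11-trien-5-olate | C/C1=C\CC/C(C)=C(\[O-])C[C@@H](C(C)=C)CC1.[K+] | intermediate
7 | (7S,1(10)E,4Z)-germacra-1(10),4,11-trien-5-yl trifluoromethanesulfonate | C/C1=C\CC/C(C)=C(\OS(=O)(=O)C(F)(F)F)C[C@@H](C(C)=C)CC1 | intermediate
8 | (7S)-germacrene A [(7S,1(10)E,4E)-germacra-1(10),4,11-triene] | C/C1=C\CC/C(C)=C/C[C@@H](C(C)=C)CC1 | intermediate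
9 | phloroglucinol (benzene-1,3,5-triol) | Oc1cc(O)cc(O)c1 | starting material
10 | 3-methyl-1-(2,4,6-trihydroxyphenyl)butan-1-one | CC(C)CC(=O)c1c(O)cc(O)cc1O | intermediate
11 | 3,5-dihydroxy-4,6,6-trimethyl-2-(3-methylbutanoyl)cyclohexa-2,4-dien-1-one | CC1=C(O)C(C)(C)C(=O)C(C(=O)CC(C)C)=C1O | intermediate
12 | 3-hydroxy-6,6-dimethyl-4-methylidene-2-(3-methylbutanoyl)cyclohex-2-ene-1,5-dione | C=C1C(=O)C(C)(C)C(=O)C(C(=O)CC(C)C)=C1O | intermediate
13 | CNP0490948.1, (1R,4S,5S,7S,10R)-1-{[2,6-dihydroxy-3,3-dimethyl-5-(3-methylbutanoyl)-4-oxocyclohexa-1,5-dien-1-yl]methyl}eudesm-11-en-4-ol (C10 methyl, C4 methyl, C1 side chain and C7 isopropenyl on one face; 4-OH and 5-H on the other) | C=C(C)[C@H]1CC[C@]2(C)[C@@H](CC3=C(O)C(C)(C)C(=O)C(C(=O)CC(C)C)=C3O)CC[C@](C)(O)[C@H]2C1 | target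

## Step count and risks

Total step count: 8. Longest linear sequence: 6 steps (steps 1, 2, 3, 4, 5 and 8, from (S)-carvone); steps 6 and 7 make the trione in parallel.

The three steps most likely to fail are steps 3, 4 and 8.

**Step 3 (facial selectivity of the isopropenyl addition).** If the bulky isopropenyl nucleophile attacks equatorially, the cis-dialkenyl carbinol forms and the oxy-Cope rearrangement would give a wrong alkene geometry. The fallback sets out from 4 and comes back at 5. Ethynylmagnesium bromide (THF, −78 °C), a small linear nucleophile with a strong preference for axial attack, gives ethynyl carbinol F1. Negishi methylalumination of the terminal alkyne (Me3Al, Cp2ZrCl2 20 mol%, CH2Cl2, 0 → 23 °C) followed by protonolysis with water places the methyl on the internal carbon and so turns the ethynyl group into the isopropenyl group of 5.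

**Step 4 (one-pot oxy-Cope/O-triflation and the labile macrocyclic enol triflate).** The triflation of the hindered tetrasubstituted enolate may be poor, or 7 may not survive isolation and the palladium hydride step. The fallback sets out from 5 and comes back at 8, bypassing 7 and step 5. Enolate 6 is generated as before and trapped with ClP(O)(OEt)2 to give enol phosphate F2. Its C–O bond is then cleaved by dissolving-metal reduction (Li, liquid NH3, THF, t-BuOH, −78 °C), which retains the alkene geometry and leaves the isolated alkenes alone.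

**Step 8 (the proposed new electrochemical cascade).** The methide 12 may instead give the hetero-Diels–Alder chroman across C1=C10, the C4 cation may lose a proton to selinene-type alkenes, 12 may dimerize, or the product enol may be over-oxidized. The fallback uses only established reaction types, sets out from 8 (with 10 for the trione part) and comes back at 13.

- Halonium-initiated transannular cyclization of germacra-1(10),4-dienes is established. NBS (1.05 equiv, NaHCO3, acetone/H2O 4:1, −20 °C) converts 8 by the same anti/anti sequence into bromo alcohol F3.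
- Free-radical formylation of the secondary bromide (Bu3SnH, AIBN, CO 80 atm, PhH, 80 °C) and equilibration with DBU to the equatorial epimer give aldehyde F4.
- In parallel, 10 is C-dimethylated (MeI 2.1 equiv, NaOMe, MeOH) to the 6-unsubstituted trione F5.
- Reductive Knoevenagel alkylation of F5 with F4 (ethylenediammonium diacetate 10 mol%, Hantzsch ester 1.2 equiv, CH2Cl2, 23 °C) passes through alkylidene trione F6 (not isolated), which is reduced in situ by transfer hydrogenation to 13.

Further compounds
F1 | step 3 | (1R,2S,5S)-1-ethynyl-2-methyl-5-(prop-1-en-2-yl)-2-vinylcyclohexan-1-ol | C#C[C@]1(O)C[C@@H](C(C)=C)CC[C@@]1(C)C=C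
F2 | step 4 | diethyl (7S,1(10)E,4Z)-germacra-1(10),4,11-trien-5-yl phosphate | C/C1=C\CC/C(C)=C(\OP(=O)(OCC)OCC)C[C@@H](C(C)=C)CC1
F3 | step 8 | (1S,4S,5S,7S,10S)-1-bromoeudesm-11-en-4-ol (Br equatorial) | C=C(C)[C@H]1CC[C@]2(C)[C@@H](Br)CC[C@](C)(O)[C@H]2C1
F4 | step 8 | (1S,4S,5S,7S,10S)-4-hydroxyeudesm-11-ene-1-carbaldehyde (formyl equatorial) | C=C(C)[C@H]1CC[C@]2(C)[C@@H](C=O)CC[C@](C)(O)[C@H]2C1
F5 | step 8 | 3,5-dihydroxy-6,6-dimethyl-2-(3-methylbutanoyl)cyclohexa-2,4-dien-1-one | CC(C)CC(=O)C1=C(O)C=C(O)C(C)(C)C1=O
F6 | step 8 | 3-hydroxy-4-{[(1R,4S,5S,7S,10R)-4-hydroxyeudesm-11-en-1-yl]methylidene}-6,6-dimethyl-2-(3-methylbutanoyl)cyclohex-2-ene-1,5-dione (alkene geometry not defined) | C=C(C)[C@H]1CC[C@]2(C)[C@@H](C=C3C(=O)C(C)(C)C(=O)C(C(=O)CC(C)C)=C3O)CC[C@](C)(O)[C@H]2C1
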